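**Remarks (assumptions).** Read from the SMILES, the prenyl ring (ring A) is 2,6-cis, (2S,6R), and the hydroxyprenyl ring (ring B) is 2',6'-trans, (2'R,6'S). C2 and C2' have the same spatial arrangement, so both rings are planned from one enantiomer of one terpene. (R)-α-Campholenic aldehyde of high enantiomeric purity is taken as purchasable (otherwise one step, ZnBr2, from the matching α-pinene oxide). Carotenoid locants are used throughout (C1 gem-dimethyl carbon, C2 arm-bearing carbon, C4=C5 ring alkene, C6 chain-bearing carbon, C7 first chain carbon; primes for ring B).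

**Retrosynthetic overview**
1. C50 = C20 + C10 + C20: Wittig at C11=C12 (ring A salt 15 + dialdehyde 21), then at C11'=C12' (ring B salt 20); the side-chain ester is reduced to the allylic alcohol last.
2. Both end groups come from one cis enone 11: ring A keeps the kinetic 2,6-cis centre, ring B gets 2',6'-trans by base equilibration at C6'; the side arms are made by Wittig reactions on a common CH2CHO handle.
3. The six-membered ring (rings A and B as one compound, before any polyene exists) is closed at C5–C6 by intramolecular alkenyl–alkenyl coupling of a Z-iodoalkene (C4=C5) with an enol triflate (C6=C7); the exocyclic diene is then hydroborated at C7, which sets C6.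
4. The precursor arises by cutting the cyclopentene of (R)-α-campholenic aldehyde (ozonolysis) and splicing C5 with its methyl in by iodo-olefination: a net one-carbon ring expansion that carries C2 and the gem-dimethyl C1 over from the terpene.
5. Enabling feature: C6 sits between the quaternary C1 (methyls C16/C17) and its own methyl C7, so the ketone gives a single enol triflate and the chain is pre-bent (Thorpe–Ingold), while the arms on C2 hold the Z-iodoalkene carbon C5 within reach of C6.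

Key step: step 5

**Step 1**
Reactants: 1 (R)-α-campholenic aldehyde
Product: 2 (4R)-4-(2,2-dimethoxyethyl)-1,5,5-trimethylcyclopent-1-ene
Conditions: HC(OMe)3, MeOH, pyridinium p-toluenesulfonate (cat.), 23 °C
Reagents that add atoms: trimethyl orthoformate, COC(OC)OC
Why: Acid-catalysed acetalisation (orthoformate as water scavenger) masks the aldehyde arm so that it stays distinct from the two carbonyl termini made in the next step; C2 is untouched.

**Step 2**
Reactants: 2 (4R)-4-(2,2-dimethoxyethyl)-1,5,5-trimethylcyclopent-1-ene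
Product: 3 (3R)-3-(2,2-dimethoxyethyl)-4,4-dimethyl-5-oxohexanal
Conditions: O3, CH2Cl2, −78 °C; then Me2S, −78 to 23 °C
Reagents that add atoms: ozone, [O-][O+]=O
Why: Ozonolysis with reductive work-up cleaves the only C=C (the ring bond that C5 will replace) to a methyl ketone at C6 and an aldehyde at C4, two termini of different reactivity.

**Step 3**
Reactants: 3 (3R)-3-(2,2-dimethoxyethyl)-4,4-dimethyl-5-oxohexanal
Product: 4 (4R,6Z)-4-(2,2-dimethoxyethyl)-7-iodo-3,3-dimethyloct-6-en-2-one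
Conditions: EtPPh3I, n-BuLi, THF, 23 °C; I2, −78 °C; NaN(SiMe3)2, −20 °C; then 3, −78 °C
Reagents that add atoms: ethyltriphenylphosphonium iodide, CC[P+](c1ccccc1)(c1ccccc1)c1ccccc1.[I-]; iodine, II
Why: Stork–Zhao-type α-iodo Wittig olefination: the unstabilised iodo-ylide attacks only the aldehyde (the tert-alkyl methyl ketone is too hindered at −78 °C) and kinetic control should give the Z-iodoalkene, with iodine cis to C3 as the ring closure needs.

**Step 4**
Reactants: 4 (4R,6Z)-4-(2,2-dimethoxyethyl)-7-iodo-3,3-dimethyloct-6-en-2-one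
Product: 5 (4R,6Z)-4-(2,2-dimethoxyethyl)-7-iodo-3,3-dimethylocta-1,6-dien-2-yl trifluoromethanesulfonate
Conditions: KN(SiMe3)2, PhNTf2, THF, −78 °C
Reagents that add atoms: N-phenylbis(trifluoromethanesulfonimide), O=S(=O)(N(c1ccccc1)S(=O)(=O)C(F)(F)F)C(F)(F)F
Why: Kinetic enol triflate formation; because C1 is quaternary the ketone can enolise only toward the C7 methyl, so a single 1,1-disubstituted enol triflate should result.

**Step 5**
Reactants: 5 (4R,6Z)-4-(2,2-dimethoxyethyl)-7-iodo-3,3-dimethylocta-1,6-dien-2-yl trifluoromethanesulfonate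
Product: 7 (4R)-4-(2,2-dimethoxyethyl)-1,5,5-trimethyl-6-methylidenecyclohex-1-ene, via alkenyl pinacol boronate 6 (not isolated)
Conditions: PdCl2(PPh3)2 (5 mol%), PPh3, B2pin2, KOPh, toluene, 50 °C; then aq K3PO4, dioxane, 80 °C
Reagents that add atoms: none
Why: Zerovalent palladium inserts into the C5–I bond with retention of the Z geometry and, with B2pin2 and KOPh, turns it into alkenyl boronate 6 (Miyaura borylation); a second oxidative addition into the C6–OTf bond, phosphate-assisted transmetalation of the tethered boronate to a seven-membered palladacycle and reductive elimination then form the C5–C6 bond. The closest known reaction type is the one-pot Miyaura borylation/intramolecular Suzuki–Miyaura coupling of two alkenyl electrophiles (compare the Stille–Kelly cyclisation). The six-membered ring closes by sp2–sp2 reductive elimination, endo with respect to C4=C5 (which stays in the ring) and exo with respect to C6=C7 (which becomes the exocyclic methylene). No stereocentre is formed; C2 is remote from the reacting carbons and the Z-iodoalkene is carried over as the ring alkene. The step needs cyclisation to beat intermolecular coupling and needs one fixed double-bond position: the gem-dimethyl group at C1 and the cis placement of chain and metal on C4=C5 secure the first, and the fact that both sp2 carbons are installed beforehand (no β-hydride elimination, no cation) secures the second, so the ring alkene cannot drift from C4=C5. Either electrophile may be borylated first, since both orders converge on the same diene.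

**Step 6**
Reactants: 7 (4R)-4-(2,2-dimethoxyethyl)-1,5,5-trimethyl-6-methylidenecyclohex-1-ene
Product: 9 [(1R,5R)-5-(2,2-dimethoxyethyl)-2,6,6-trimethylcyclohex-2-en-1-yl]methanol, via B-alkyl-9-BBN adduct 8 (not isolated)
Conditions: 9-BBN, THF, 0 to 23 °C; then NaOH, H2O2, 0 °C
Reagents that add atoms: hydrogen peroxide, OO
Why: Anti-Markovnikov hydroboration–oxidation: 9-BBN should attack only the 1,1-disubstituted exocyclic alkene, boron going to C7 and hydrogen to C6 from the ring face opposite the pseudo-axial C1 methyl, which sets C6 cis to the C2 arm (kinetic substrate control, the same facial bias as in kinetic protonation of irone-type dienol derivatives).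

**Step 7**
Reactants: 9 [(1R,5R)-5-(2,2-dimethoxyethyl)-2,6,6-trimethylcyclohex-2-en-1-yl]methanol
Product: 10 (1R,5R)-5-(2,2-dimethoxyethyl)-2,6,6-trimethylcyclohex-2-ene-1-carbaldehyde
Conditions: Dess–Martin periodinane, pyridine, CH2Cl2, 0 °C
Reagents that add atoms: none
Why: Dess–Martin oxidation under buffered, non-basic conditions should take the primary alcohol to the aldehyde without epimerising the allylic α-centre C6.

**Step 8**
Reactants: 10 (1R,5R)-5-(2,2-dimethoxyethyl)-2,6,6-trimethylcyclohex-2-ene-1-carbaldehyde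
Product: 11 (3E)-4-[(1R,5R)-5-(2,2-dimethoxyethyl)-2,6,6-trimethylcyclohex-2-en-1-yl]but-3-en-2-one
Conditions: Ph3P=CHC(O)CH3, toluene, 80 °C
Reagents that add atoms: 1-(triphenylphosphoranylidene)propan-2-one, CC(=O)C=P(c1ccccc1)(c1ccccc1)c1ccccc1
Why: Wittig olefination with a stabilised, weakly basic keto-ylide should give the E-enone (α-ionone type) and leave the labile C6 centre as it is.

**Step 9**
Reactants: 11 (3E)-4-[(1R,5R)-5-(2,2-dimethoxyethyl)-2,6,6-trimethylcyclohex-2-en-1-yl]but-3-en-2-one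
Product: 12 2-[(1R,5R)-4,6,6-trimethyl-5-[(1E)-3-oxobut-1-en-1-yl]cyclohex-3-en-1-yl]acetaldehyde
Conditions: 1 M aq HCl, THF, 23 °C
Reagents that add atoms: water, O
Why: Mild acid hydrolysis of the dimethyl acetal frees the side-arm aldehyde; the enone and the isolated ring alkene tolerate dilute acid at room temperature.

**Step 10**
Reactants: 12 2-[(1R,5R)-4,6,6-trimethyl-5-[(1E)-3-oxobut-1-en-1-yl]cyclohex-3-en-1-yl]acetaldehyde
Product: 13 (3E)-4-[(1R,5S)-2,6,6-trimethyl-5-(3-methylbut-2-en-1-yl)cyclohex-2-en-1-yl]but-3-en-2-one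
Conditions: i-PrPPh3I, n-BuLi, THF, −78 to 0 °C
Reagents that add atoms: isopropyltriphenylphosphonium iodide, CC(C)[P+](c1ccccc1)(c1ccccc1)c1ccccc1.[I-]
Why: Wittig olefination with the unstabilised isopropylidene ylide is much faster at the unhindered aldehyde than at the conjugated methyl ketone and installs the prenyl group of ring A (no alkene geometry is at stake).

**Step 11**
Reactants: 13 (3E)-4-[(1R,5S)-2,6,6-trimethyl-5-(3-methylbut-2-en-1-yl)cyclohex-2-en-1-yl]but-3-en-2-one
Product: 14 (1E)-3-methyl-1-[(1R,5S)-2,6,6-trimethyl-5-(3-methylbut-2-en-1-yl)cyclohex-2-en-1-yl]penta-1,4-dien-3-ol (both carbinol epimers)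
Conditions: CH2=CHMgBr, THF, −78 to 0 °C
Reagents that add atoms: vinylmagnesium bromide, C=C[Mg]Br
Why: Grignard 1,2-addition to the methyl ketone gives the tertiary divinyl carbinol; its new centre is formed without control and is destroyed in the next step.

**Step 12**
Reactants: 14 (1E)-3-methyl-1-[(1R,5S)-2,6,6-trimethyl-5-(3-methylbut-2-en-1-yl)cyclohex-2-en-1-yl]penta-1,4-dien-3-ol
Product: 15 [(2E,4E)-3-methyl-5-[(1R,5S)-2,6,6-trimethyl-5-(3-methylbut-2-en-1-yl)cyclohex-2-en-1-yl]penta-2,4-dien-1-yl]triphenylphosphonium bromide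
Conditions: PPh3·HBr, MeOH, 23 °C
Reagents that add atoms: triphenylphosphine hydrobromide, Br.P(c1ccccc1)(c1ccccc1)c1ccccc1
Why: Ionisation of the tertiary bis-allylic alcohol and capture of the pentadienyl cation by PPh3 at the unhindered terminus (allylic transposition) is the standard end-group reaction of carotenoid synthesis and should give mainly the 9E salt.

**Step 13**
Reactants: 11 (3E)-4-[(1R,5R)-5-(2,2-dimethoxyethyl)-2,6,6-trimethylcyclohex-2-en-1-yl]but-3-en-2-one
Product: 16 (3E)-4-[(1S,5R)-5-(2,2-dimethoxyethyl)-2,6,6-trimethylcyclohex-2-en-1-yl]but-3-en-2-one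
Conditions: NaOMe (0.2 equiv), MeOH, 23 °C
Reagents that add atoms: none
Why: Base equilibration through the extended dienolate epimerises C6'; the trans isomer (side chain pseudo-axial, free of allylic strain with the C5' methyl, C2' arm equatorial) should be the thermodynamic one, as in the cis-to-trans epimerisation of α-irone.

**Step 14**
Reactants: 16 (3E)-4-[(1S,5R)-5-(2,2-dimethoxyethyl)-2,6,6-trimethylcyclohex-2-en-1-yl]but-3-en-2-one
Product: 17 2-[(1R,5S)-4,6,6-trimethyl-5-[(1E)-3-oxobut-1-en-1-yl]cyclohex-3-en-1-yl]acetaldehyde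
Conditions: 1 M aq HCl, THF, 23 °C
Reagents that add atoms: water, O
Why: Acetal hydrolysis as in step 9; dilute acid does not enolise the enone, so the trans centre is kept.

**Step 15**
Reactants: 17 2-[(1R,5S)-4,6,6-trimethyl-5-[(1E)-3-oxobut-1-en-1-yl]cyclohex-3-en-1-yl]acetaldehyde
Product: 18 ethyl (2E)-2-methyl-4-[(1R,5S)-4,6,6-trimethyl-5-[(1E)-3-oxobut-1-en-1-yl]cyclohex-3-en-1-yl]but-2-enoate
Conditions: Ph3P=C(CH3)CO2Et, CH2Cl2, 23 °C
Reagents that add atoms: ethyl 2-(triphenylphosphoranylidene)propanoate, CCOC(=O)C(C)=P(c1ccccc1)(c1ccccc1)c1ccccc1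
Why: The stabilised α-methyl ylide reacts only with the aldehyde (not with the enone) and should give the E-trisubstituted enoate, the masked form of the (E)-4-hydroxy-3-methylbut-2-enyl arm.

**Step 16**
Reactants: 18 ethyl (2E)-2-methyl-4-[(1R,5S)-4,6,6-trimethyl-5-[(1E)-3-oxobut-1-en-1-yl]cyclohex-3-en-1-yl]but-2-enoate
Product: 19 ethyl (2E)-4-[(1R,5S)-5-[(1E)-3-hydroxy-3-methylpenta-1,4-dien-1-yl]-4,6,6-trimethylcyclohex-3-en-1-yl]-2-methylbut-2-enoate (both carbinol epimers)
Conditions: CH2=CHMgBr (1.2 equiv), THF, −78 °C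
Reagents that add atoms: vinylmagnesium bromide, C=C[Mg]Br
Why: Grignard 1,2-addition is chemoselective for the ketone over the α-methyl enoate at −78 °C; the new carbinol centre is again of no consequence.

**Step 17**
Reactants: 19 ethyl (2E)-4-[(1R,5S)-5-[(1E)-3-hydroxy-3-methylpenta-1,4-dien-1-yl]-4,6,6-trimethylcyclohex-3-en-1-yl]-2-methylbut-2-enoate
Product: 20 [(2E,4E)-5-[(1S,5R)-5-[(2E)-4-ethoxy-3-methyl-4-oxobut-2-en-1-yl]-2,6,6-trimethylcyclohex-2-en-1-yl]-3-methylpenta-2,4-dien-1-yl]triphenylphosphonium bromide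
Conditions: PPh3·HBr, EtOH/CH2Cl2, 23 °C
Reagents that add atoms: triphenylphosphine hydrobromide, Br.P(c1ccccc1)(c1ccccc1)c1ccccc1
Why: Same ionisation/phosphine capture with allylic transposition as in step 12; the enoate arm is inert to PPh3·HBr.

**Step 18**
Reactants: 15 [(2E,4E)-3-methyl-5-[(1R,5S)-2,6,6-trimethyl-5-(3-methylbut-2-en-1-yl)cyclohex-2-en-1-yl]penta-2,4-dien-1-yl]triphenylphosphonium bromide; 21 (2E,4E,6E)-2,7-dimethylocta-2,4,6-trienedial
Product: 23 (2E,4E,6E,8E,10E,12E)-2,7,11-trimethyl-13-[(1R,5S)-2,6,6-trimethyl-5-(3-methylbut-2-en-1-yl)cyclohex-2-en-1-yl]trideca-2,4,6,8,10,12-hexaenal, via dienyl ylide 22 (not isolated)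
Conditions: 21 (3 equiv), NaOEt, EtOH/CH2Cl2, 0 to 23 °C; then I2 (cat.), hexane, 23 °C
Reagents that add atoms: none
Why: Wittig olefination of the excess symmetrical C10 dialdehyde with the dienyl ylide forms C11=C12 once; the Z/E mixture at the new bond should be equilibrated to all-E by iodine catalysis.

**Step 19**
Reactants: 23 (2E,4E,6E,8E,10E,12E)-2,7,11-trimethyl-13-[(1R,5S)-2,6,6-trimethyl-5-(3-methylbut-2-en-1-yl)cyclohex-2-en-1-yl]trideca-2,4,6,8,10,12-hexaenal; 20 [(2E,4E)-5-[(1S,5R)-5-[(2E)-4-ethoxy-3-methyl-4-oxobut-2-en-1-yl]-2,6,6-trimethylcyclohex-2-en-1-yl]-3-methylpenta-2,4-dien-1-yl]triphenylphosphonium bromide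
Product: 25 ethyl (2E)-2-methyl-4-[(2S,6R,2'R,6'S)-2-(3-methylbut-2-en-1-yl)-ε,ε-caroten-2'-yl]but-2-enoate, via dienyl ylide 24 (not isolated)
Conditions: NaOEt, EtOH/CH2Cl2, 0 to 23 °C; then heptane, 90 °C
Reagents that add atoms: none
Why: The second Wittig olefination forms C11'=C12' and completes the C50 skeleton; heating should equilibrate the new bond to the all-E polyene, and the ethyl ester survives ethoxide unchanged.

**Step 20**
Reactants: 25 ethyl (2E)-2-methyl-4-[(2S,6R,2'R,6'S)-2-(3-methylbut-2-en-1-yl)-ε,ε-caroten-2'-yl]but-2-enoate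
Product: 26 (2S,6R,2'R,6'S)-2'-[(2E)-4-hydroxy-3-methylbut-2-en-1-yl]-2-(3-methylbut-2-en-1-yl)-ε,ε-carotene (target, CNP0304855.1)
Conditions: i-Bu2AlH, CH2Cl2, −78 °C
Reagents that add atoms: none
Why: i-Bu2AlH reduces the α,β-unsaturated ester 1,2 to the primary allylic alcohol at low temperature without touching the polyene or the two ring alkenes.

**Compound list**
1 | (R)-α-campholenic aldehyde, 2-[(1R)-2,2,3-trimethylcyclopent-3-en-1-yl]acetaldehyde | O=CC[C@H]1CC=C(C)C1(C)C | starting material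
2 | (4R)-4-(2,2-dimethoxyethyl)-1,5,5-trimethylcyclopent-1-ene | COC(OC)C[C@H]1CC=C(C)C1(C)C | intermediate
3 | (3R)-3-(2,2-dimethoxyethyl)-4,4-dimethyl-5-oxohexanal | COC(OC)C[C@@H](CC=O)C(C)(C)C(C)=O | intermediate
4 | (4R,6Z)-4-(2,2-dimethoxyethyl)-7-iodo-3,3-dimethyloct-6-en-2-one | COC(OC)C[C@@H](C/C=C(\I)C)C(C)(C)C(C)=O | intermediate
5 | (4R,6Z)-4-(2,2-dimethoxyethyl)-7-iodo-3,3-dimethylocta-1,6-dien-2-yl trifluoromethanesulfonate | COC(OC)C[C@@H](C/C=C(\I)C)C(C)(C)C(=C)OS(=O)(=O)C(F)(F)F | intermediate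
6 | (4R,6E)-4-(2,2-dimethoxyethyl)-3,3-dimethyl-7-(4,4,5,5-tetramethyl-1,3,2-dioxaborolan-2-yl)octa-1,6-dien-2-yl trifluoromethanesulfonate | COC(OC)C[C@@H](C/C=C(\B1OC(C)(C)C(C)(C)O1)C)C(C)(C)C(=C)OS(=O)(=O)C(F)(F)F | intermediate (not isolated)
7 | (4R)-4-(2,2-dimethoxyethyl)-1,5,5-trimethyl-6-methylidenecyclohex-1-ene | COC(OC)C[C@H]1CC=C(C)C(=C)C1(C)C | intermediate
8 | 9-{[(1R,5R)-5-(2,2-dimethoxyethyl)-2,6,6-trimethylcyclohex-2-en-1-yl]methyl}-9-borabicyclo[3.3.1]nonane | COC(OC)C[C@H]1CC=C(C)[C@@H](CB2C3CCCC2CCC3)C1(C)C | intermediate (not isolated)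
9 | [(1R,5R)-5-(2,2-dimethoxyethyl)-2,6,6-trimethylcyclohex-2-en-1-yl]methanol (cis) | COC(OC)C[C@H]1CC=C(C)[C@@H](CO)C1(C)C | intermediate
10 | (1R,5R)-5-(2,2-dimethoxyethyl)-2,6,6-trimethylcyclohex-2-ene-1-carbaldehyde (cis) | COC(OC)C[C@H]1CC=C(C)[C@@H](C=O)C1(C)C | intermediate
11 | (3E)-4-[(1R,5R)-5-(2,2-dimethoxyethyl)-2,6,6-trimethylcyclohex-2-en-1-yl]but-3-en-2-one (cis) | COC(OC)C[C@H]1CC=C(C)[C@@H](/C=C/C(C)=O)C1(C)C | intermediate
12 | 2-[(1R,5R)-4,6,6-trimethyl-5-[(1E)-3-oxobut-1-en-1-yl]cyclohex-3-en-1-yl]acetaldehyde (cis) | O=CC[C@H]1CC=C(C)[C@@H](/C=C/C(C)=O)C1(C)C | intermediate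
13 | (3E)-4-[(1R,5S)-2,6,6-trimethyl-5-(3-methylbut-2-en-1-yl)cyclohex-2-en-1-yl]but-3-en-2-one (cis, ring A) | CC(C)=CC[C@H]1CC=C(C)[C@@H](/C=C/C(C)=O)C1(C)C | intermediate
14 | (1E)-3-methyl-1-[(1R,5S)-2,6,6-trimethyl-5-(3-methylbut-2-en-1-yl)cyclohex-2-en-1-yl]penta-1,4-dien-3-ol (carbinol epimers) | CC(C)=CC[C@H]1CC=C(C)[C@@H](/C=C/C(C)(O)C=C)C1(C)C | intermediate
15 | [(2E,4E)-3-methyl-5-[(1R,5S)-2,6,6-trimethyl-5-(3-methylbut-2-en-1-yl)cyclohex-2-en-1-yl]penta-2,4-dien-1-yl]triphenylphosphonium bromide | CC(C)=CC[C@H]1CC=C(C)[C@@H](/C=C/C(C)=C/C[P+](c2ccccc2)(c2ccccc2)c2ccccc2)C1(C)C.[Br-] | intermediate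
16 | (3E)-4-[(1S,5R)-5-(2,2-dimethoxyethyl)-2,6,6-trimethylcyclohex-2-en-1-yl]but-3-en-2-one (trans) | COC(OC)C[C@H]1CC=C(C)[C@H](/C=C/C(C)=O)C1(C)C | intermediate
17 | 2-[(1R,5S)-4,6,6-trimethyl-5-[(1E)-3-oxobut-1-en-1-yl]cyclohex-3-en-1-yl]acetaldehyde (trans) | O=CC[C@H]1CC=C(C)[C@H](/C=C/C(C)=O)C1(C)C | intermediate
18 | ethyl (2E)-2-methyl-4-[(1R,5S)-4,6,6-trimethyl-5-[(1E)-3-oxobut-1-en-1-yl]cyclohex-3-en-1-yl]but-2-enoate (trans, ring B) | CCOC(=O)/C(C)=C/C[C@H]1CC=C(C)[C@H](/C=C/C(C)=O)C1(C)C | intermediate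
19 | ethyl (2E)-4-[(1R,5S)-5-[(1E)-3-hydroxy-3-methylpenta-1,4-dien-1-yl]-4,6,6-trimethylcyclohex-3-en-1-yl]-2-methylbut-2-enoate (carbinol epimers) | CCOC(=O)/C(C)=C/C[C@H]1CC=C(C)[C@H](/C=C/C(C)(O)C=C)C1(C)C | intermediate
20 | [(2E,4E)-5-[(1S,5R)-5-[(2E)-4-ethoxy-3-methyl-4-oxobut-2-en-1-yl]-2,6,6-trimethylcyclohex-2-en-1-yl]-3-methylpenta-2,4-dien-1-yl]triphenylphosphonium bromide | CCOC(=O)/C(C)=C/C[C@H]1CC=C(C)[C@H](/C=C/C(C)=C/C[P+](c2ccccc2)(c2ccccc2)c2ccccc2)C1(C)C.[Br-] | intermediate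
21 | (2E,4E,6E)-2,7-dimethylocta-2,4,6-trienedial | O=C/C(C)=C/C=C/C=C(C)/C=O | starting material
22 | {(2E,4E)-3-methyl-5-[(1R,5S)-2,6,6-trimethyl-5-(3-methylbut-2-en-1-yl)cyclohex-2-en-1-yl]penta-2,4-dien-1-ylidene}triphenylphosphorane | CC(C)=CC[C@H]1CC=C(C)[C@@H](/C=C/C(C)=C/C=P(c2ccccc2)(c2ccccc2)c2ccccc2)C1(C)C | intermediate (not isolated)
23 | (2E,4E,6E,8E,10E,12E)-2,7,11-trimethyl-13-[(1R,5S)-2,6,6-trimethyl-5-(3-methylbut-2-en-1-yl)cyclohex-2-en-1-yl]trideca-2,4,6,8,10,12-hexaenal | CC(C)=CC[C@H]1CC=C(C)[C@@H](/C=C/C(C)=C/C=C/C(C)=C/C=C/C=C(C)/C=O)C1(C)C | intermediate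
24 | ethyl (2E)-2-methyl-4-[(1R,5S)-4,6,6-trimethyl-5-[(1E,3E)-3-methyl-5-(triphenylphosphoranylidene)penta-1,3-dien-1-yl]cyclohex-3-en-1-yl]but-2-enoate | CCOC(=O)/C(C)=C/C[C@H]1CC=C(C)[C@H](/C=C/C(C)=C/C=P(c2ccccc2)(c2ccccc2)c2ccccc2)C1(C)C | intermediate (not isolated)
25 | ethyl (2E)-2-methyl-4-[(2S,6R,2'R,6'S)-2-(3-methylbut-2-en-1-yl)-ε,ε-caroten-2'-yl]but-2-enoate | CC(C)=CC[C@H]1CC=C(C)[C@@H](/C=C/C(C)=C/C=C/C(C)=C/C=C/C=C(C)/C=C/C=C(C)/C=C/[C@H]2C(C)=CC[C@H](C/C=C(\C)C(=O)OCC)C2(C)C)C1(C)C | intermediate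
26 | (2S,6R,2'R,6'S)-2'-[(2E)-4-hydroxy-3-methylbut-2-en-1-yl]-2-(3-methylbut-2-en-1-yl)-ε,ε-carotene | CC(C)=CC[C@H]1CC=C(C)[C@@H](/C=C/C(C)=C/C=C/C(C)=C/C=C/C=C(C)/C=C/C=C(C)/C=C/[C@H]2C(C)=CC[C@H](C/C=C(\C)CO)C2(C)C)C1(C)C | target

**Totals.** Total step count: 20. Longest linear sequence: 15 steps (steps 1–8, then either 9–12 and 18–20 or 13–17 and 19–20).

**Steps most likely to fail, with fallbacks**

Step 6 – poor facial selectivity in the hydroboration, so that C6 is delivered as an epimer mixture (both faces of the exocyclic alkene are flanked by a C1 methyl). The fallback sets the centre by kinetic protonation instead of hydroboration. It sets out from aldehyde 10 carried through as the epimer mixture: TBSOTf and Et3N in CH2Cl2 should give the silyl dienol ether tert-butyl{[(5R)-5-(2,2-dimethoxyethyl)-2,6,6-trimethylcyclohex-2-en-1-ylidene]methoxy}dimethylsilane F1, in which C6 is trigonal. Low-temperature protodesilylation (n-Bu4NF, AcOH, THF, −78 °C) then protonates C6 from the less hindered face and comes back to 10 as the cis epimer. Any trans alcohol separated after step 6 is not lost, since it can be fed into the ring B branch.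

Step 13 – incomplete equilibration at C6', or leakage of the trienolate into the ring-conjugated (β-type) isomer by protonation at C4'. The fallback moves the epimerisation to the aldehyde level, where a simple enolate is involved and far milder base suffices. It sets out from cis aldehyde 10: catalytic DBU in CH2Cl2 at 23 °C should equilibrate it to (1S,5R)-5-(2,2-dimethoxyethyl)-2,6,6-trimethylcyclohex-2-ene-1-carbaldehyde F2, and Wittig olefination of F2 with Ph3P=CHC(O)CH3 (toluene, 80 °C) comes back to trans enone 16.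

Step 5 – competing intermolecular coupling, protodeboronation, or slow oxidative addition at the hindered enol triflate. The fallback closes the same bond by carbonyl addition instead of cross-coupling. It sets out from iodo ketone 4: iodine–lithium exchange (t-BuLi, THF/pentane, −100 °C) and intramolecular 1,2-addition of the alkenyllithium to the C6 ketone should give (5R)-5-(2,2-dimethoxyethyl)-1,2,6,6-tetramethylcyclohex-2-en-1-ol F3 (carbinol epimers). Syn-dehydration with Burgess reagent (benzene, 50 °C), for which only the C7 methyl offers a β-hydrogen, comes back to diene 7.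

**Further compounds**
F1 | step 6 | tert-butyl{[(5R)-5-(2,2-dimethoxyethyl)-2,6,6-trimethylcyclohex-2-en-1-ylidene]methoxy}dimethylsilane | COC(OC)C[C@H]1CC=C(C)C(=CO[Si](C)(C)C(C)(C)C)C1(C)C
F2 | step 13 | (1S,5R)-5-(2,2-dimethoxyethyl)-2,6,6-trimethylcyclohex-2-ene-1-carbaldehyde | COC(OC)C[C@H]1CC=C(C)[C@H](C=O)C1(C)C
F3 | step 5 | (5R)-5-(2,2-dimethoxyethyl)-1,2,6,6-tetramethylcyclohex-2-en-1-ol | COC(OC)C[C@H]1CC=C(C)C(C)(O)C1(C)C
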